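All runs were computed with made-up constants, and the scatter is random.

Time had stopped paying in the gamma flask at 0 °C: it read 12.3 % at 0.500 d and 14.0 % at 6.00 d, with a scatter of 1 percentage point. I had to choose what to do to it at 8.0 d.

| setting | gamma | theta | flask |
|---|---|---|---|
| substrate | 0.20 M | 0.13 M | 0.20 M |
| reagent | 0.60 M | 0.60 M | 0.600 M |
| free catalyst | 5 mM | 5 mM | 5.0 mM |
| impurity | 5.1 mM | 5.1 mM | 5.1 mM |
| temperature | 0 °C | 6 °C | 0 °C |
| remark | the very flask that is asked about, followed so far | run made earlier |  |
| time |  |  | 8.0 d |

| gamma: time / d | gamma: product / % | theta: time / d | theta: product / % |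
|---|---|---|---|
| 0.500 | 12.3 | 0.208 | 17.0 |
| 0.833 | 10.4 | 0.500 | 21.0 |
| 1.25 | 12.4 | 1.04 | 23.1 |
| 1.67 | 12.6 | 1.67 | 22.5 |
| 3.00 | 14.5 | 2.00 | 22.0 |
| 4.00 | 12.0 | 3.00 | 21.6 |
| 6.00 | 14.0 | 4.00 | 22.5 |

(standard deviation of a reading: 1 percentage point)

- dawn: change nothing and wait 2.5 d more
- noon: at 8.0 d add free catalyst, 100 % of the amount charged, then wait 2.5 d
- dusk: at 8.0 d raise the temperature by 10 K, then wait 2.5 d
- midnight: at 8.0 d add reagent, 100 % of the amount charged, then wait 2.5 d

* product, in percent of the substrate first charged, at 8.0 d
* what to do for the largest gain in product; "none" if nothing gains more than 2 percentage points (dawn / noon / dusk / midnight / none)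
* product present, in percent of the substrate first charged, after dawn
* product present, in percent of the substrate first charged, after midnight

- additions bring no volume worth counting
- what was read earlier has a scatter of 1 percentage point, one standard deviation
- a reading or a percentage of product counts all its forms, free or not

I first asked whether the two runs stopped at a percentage or at an amount. Averaged from 0.500 d on, gamma read 12.6 %, which is 25.2 mM of product. Averaged from 0.500 d on, theta read 22.1 %, which is 28.8 mM. The percentages differ by a factor of 1.75, but the amounts differ by less, a factor of 1.14. Both runs were charged with 5 mM of free catalyst, and gamma stopped with its product below the 0.20 M of substrate charged. So I read the stop as a catalyst that dies. Dividing gamma's amount by its free catalyst gives 5.04: this is the turnover number, the product made per catalyst charged before the flask stops. Theta gives 5.75 at 6 °C, but I carried gamma's value, read at the flask's own temperature.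

For 8.0 d my reckoning gave 12.6 %. On that reading I expected waiting, reagent and warming each to stay under the margin. A second charge of free catalyst, at the same turnover number, should add 13 points, above the margin of 2 points. I would charge free catalyst.

The forecast gave 13 % (12 % to 14.5 %), a little above my figure, with 13.2 % after dawn and 13.4 % after midnight. It chose noon: “Fresh catalyst should give roughly another 12 points or more”.

The flask gave 13.3 % at 8.0 d, 13.3 % after dawn and 13.3 % after midnight. The best option was noon, which gained 87 points, far beyond my 13 points.

    catalyst intermediate B ⇌ free catalyst + product (K = 0.625 M, k = 429 /h, Ea = 71.0 kJ/mol, ΔH = −16.0 kJ/mol)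
    crystals ⇌ product, rate k2*(cs2 - [product]) while solid is left; crystals form when [product] > cs2 (solubility = 4.90 mM, k = 2.14 /h)
    free catalyst + product ⇌ idle complex, settled at all times (K = 69.0 /M, ΔH = −53.0 kJ/mol)
    reagent + free catalyst → catalyst intermediate A (k = 20.6 /M/h, Ea = 68.0 kJ/mol)
    free catalyst + impurity → spent catalyst (k = 1790 /M/h, Ea = 56.0 kJ/mol)
    substrate + catalyst intermediate A ⇌ catalyst intermediate B (K = 330 /M, k = 48.3 /M/h, Ea = 46.0 kJ/mol, ΔH = 9.00 kJ/mol)
    (constants at 0 °C)

In the asked flask my 5.04 turnovers had stood for 12.6 %, and at 8.00 d spent catalyst was >99.9 % of the catalyst charged, with impurity at 1.96 % of its own charge. The neighbouring flask kept the same charges of free catalyst and impurity but held 0.080 M of substrate, so the same 5.04 turnovers gave me 31.5 %. That flask gave 33.2 %, with spent catalyst at >99.9 % and substrate at 67 % of its charge.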